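Numbering: seven-membered ring C10(=CH2)–C1–C5–C6(OH)–C7(side chain)–C8–C9(OAc); cyclopentene C1–C5. The route rests on the C9–C10 disconnection. It exploits that O6 and O9 are cis and 1,4-related across C7–C8, while C9 adjoins the methylene carbon C10. C6–O and C9 are tied as a γ-butyrolactone, a ring absent from the target, on a preformed trans-disubstituted methylcyclopentene bearing a 1-iodovinyl group at C1. Iodine–lithium exchange sends the vinyl anion into the lactone carbonyl. The carbocycle closes through an oxygen-bridged hemiketal, the bridge opens to release C6–OH and a C9 enone, and reduction in the same flask sets C9.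

Key step: step 10

Remark on the chemistry: side-chain atoms run from C11 (methyl-bearing) to C15 (carbinol); in step 4 the ligand enantiomer is taken to be the one that gives the 1S adduct.

Step 1
Reactants: 1 (S)-citronellal [(3S)-3,7-dimethyloct-6-enal]; 2 SAMP [(2S)-2-(methoxymethyl)pyrrolidin-1-amine]
Product: 3 (E)-SAMP hydrazone of (S)-citronellal
Conditions: Et2O, MgSO4, 0 °C → rt
Reagents that add atoms: none
Why: Hydrazone formation from an aldehyde and a 1,1-dialkylhydrazine is fast and complete under dehydrating conditions and leaves C11 untouched.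

Step 2
Reactants: 3 (E)-SAMP hydrazone of (S)-citronellal; 4 methyl bromoacetate
Product: 5 methyl (3R,4S)-3-[(E)-{[(2S)-2-(methoxymethyl)pyrrolidin-1-yl]imino}methyl]-4,8-dimethylnon-7-enoate
Conditions: LiN(i-Pr)2, THF, 0 °C; then 4, −100 °C → rt
Reagents that add atoms: none
Why: SAMP-hydrazone α-alkylation: the methoxy-chelated lithio-azaenolate is alkylated by the activated bromide on its open face, which should set C7 as R under auxiliary control regardless of the neighbouring C11 centre.

Step 3
Reactants: 5 alkylated SAMP hydrazone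
Product: 6 methyl (3R,4S)-3-formyl-4,8-dimethylnon-7-enoate
Conditions: sat. aq. oxalic acid, Et2O, rt
Reagents that add atoms: water, O
Why: Mild biphasic acid hydrolysis of the hydrazone frees the aldehyde without enolising C7 and spares the ester and the trisubstituted alkene.

Step 4
Reactants: 7 (1-bromovinyl)trimethylsilane; 8 cyclopent-2-en-1-one; 6 methyl (3R,4S)-3-formyl-4,8-dimethylnon-7-enoate
Product: 12 keto lactone (4R,5S)-4-[(2S)-6-methylhept-5-en-2-yl]-5-{(1S,5S)-2-oxo-5-[1-(trimethylsilyl)vinyl]cyclopentyl}oxolan-2-one (C1/C5 trans on the cyclopentanone; C6/C7 trans on the lactone), via silylvinyl Grignard reagent 9 (not isolated), via bromomagnesium enolate 10 (not isolated), via aldol hydroxy ester 11 (not isolated)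
Conditions: Mg, THF, rt (7 → 9); CuBr·SMe2 (5 mol %), TADDOL-derived phosphine–phosphite ligand (6 mol %), 8 (slight excess over 9), 2-MeTHF, −78 °C; then 6, −78 °C; AcOH quench; then PPTS (cat.), CH2Cl2, rt
Reagents that add atoms: magnesium, [Mg] (stays only in 9 and 10)
Why: Copper-catalysed asymmetric conjugate addition of a Grignard reagent with aldol trapping (three-component coupling) and lactonisation: the chiral copper complex sets C1, the aldehyde reaches enolate 10 anti to the new C1 substituent (C5, trans), and the closed chair transition state of the ring-bound E(O)-enolate (anti aldol) coincides with Felkin–Anh attack on 6 with the sec-alkyl group as the large substituent, so C6 is set in a fully matched sense before the γ-hydroxy ester closes to the trans-lactone.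

Step 5
Reactants: 12 keto lactone
Product: 14 (4R,5S)-4-[(2S,4E)-6-hydroxy-6-methylhept-4-en-2-yl]-5-{(1S,5S)-2-oxo-5-[1-(trimethylsilyl)vinyl]cyclopentyl}oxolan-2-one, via β-hydroxy selenide 13 (not isolated)
Conditions: N-(phenylselanyl)phthalimide, H2O, camphorsulfonic acid (cat.), CH2Cl2, rt; then mCPBA, −78 °C; i-Pr2NEt, → rt
Reagents that add atoms: water, O; N-(phenylselanyl)phthalimide, O=C1c2ccccc2C(=O)N1[Se]c1ccccc1 (selenium stays only in 13)
Why: Markovnikov hydroxyselenation followed by selenoxide syn-elimination: the selenium electrophile picks the most electron-rich (trisubstituted) alkene, water opens the seleniranium ion at the tertiary carbon C15, and the selenoxide can only eliminate towards C13, giving the E-allylic tertiary alcohol.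

Step 6
Reactants: 14 tertiary allylic alcohol
Product: 15 triethylsilyl ether of 14
Conditions: Et3SiOTf, 2,6-lutidine, CH2Cl2, −78 °C
Reagents that add atoms: triethylsilyl triflate, CC[Si](CC)(CC)OS(=O)(=O)C(F)(F)F
Why: Silylation with a silyl triflate is strong enough for a tertiary alcohol, and the weak hindered base at low temperature should leave the ketone and its β-acyloxy group alone.

Step 7
Reactants: 15 triethylsilyl ether
Product: 16 (4R,5S)-5-[(1S,5S)-5-(1-iodovinyl)-2-oxocyclopentyl]-4-[(2S,4E)-6-methyl-6-(triethylsilyloxy)hept-4-en-2-yl]oxolan-2-one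
Conditions: N-iodosuccinimide, MeCN, 0 °C → rt, dark
Reagents that add atoms: N-iodosuccinimide, O=C1CCC(=O)N1I
Why: Ipso-iododesilylation of a 1-silylvinyl group: the vinylsilane is the only nucleophilic alkene left, since the side-chain alkene is 1,2-disubstituted and both deactivated and shielded by the allylic silyl ether.

Step 8
Reactants: 16 iodovinyl ketone
Product: 17 (4R,5S)-5-[(1S,2S,5S)-2-hydroxy-5-(1-iodovinyl)-2-methylcyclopentyl]-4-[(2S,4E)-6-methyl-6-(triethylsilyloxy)hept-4-en-2-yl]oxolan-2-one
Conditions: MeLi, CeCl3 (anhydrous), THF, −78 °C; then 16, −78 °C; aq. NH4Cl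
Reagents that add atoms: methyllithium, [Li]C
Why: Organocerium 1,2-addition: the non-basic reagent adds to the ketone faster than to the lactone, without enolisation, β-elimination of the acyloxy group or iodine–metal exchange, and from the face anti to the C5 substituent, so the new hydroxyl is trans to H5.

Step 9
Reactants: 17 tertiary cyclopentanol
Product: 18 (4R,5S)-5-[(1R,5S)-5-(1-iodovinyl)-2-methylcyclopent-2-en-1-yl]-4-[(2S,4E)-6-methyl-6-(triethylsilyloxy)hept-4-en-2-yl]oxolan-2-one
Conditions: methyl N-(triethylammoniosulfonyl)carbamate (Burgess reagent), toluene, 60 °C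
Reagents that add atoms: none
Why: Burgess dehydration (syn Ei elimination): H5 is anti to the sulfamate and cannot be reached, so elimination should go towards C3 to the endocyclic trisubstituted alkene, which is favoured over the exocyclic isomer in a five-membered ring.

Step 10
Reactants: 18 iodovinyl cyclopentenyl lactone
Product: 22 diol (3aR,4S,5R,7R,8aS)-3-methyl-8-methylidene-5-[(2S,4E)-6-methyl-6-(triethylsilyloxy)hept-4-en-2-yl]-1,3a,4,5,6,7,8,8a-octahydroazulene-4,7-diol, via vinyllithium 19 (not isolated), via bridged lithium hemiketal 20 (not isolated), via hydroxy enone 21 (not isolated)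
Conditions: t-BuLi (2.1 equiv), Et2O/pentane, −78 °C; then precooled MeOH, CeCl3·7H2O, NaBH4, −78 → −20 °C
Reagents that add atoms: tert-butyllithium, [Li]C(C)(C)C (lithium stays only in 19 and 20)
Why: t-BuLi exchanges the vinylic iodine, and vinyllithium 19 attacks the lactone C9=O from the face that carries C5, which on the trans-lactone is opposite to the C7 side chain, giving bridged lithium hemiketal 20; protonation lets the oxygen bridge open to hydroxy enone 21, which NaBH4/CeCl3 reduces at the carbonyl. The closest known reaction types are the halogen–lithium-exchange-initiated (Parham-type) intramolecular acylation of vinyl- and aryllithiums by esters and lactones, and the Luche reduction. The carbocycle closes 7-exo-trig at C9, but because O6 already links C6 to C9 the bond forms through a six-membered chair (C10–C1–C5–C6–O–C9, 6-exo-trig) with the trans-fused cyclopentene bonds equatorial, which avoids the usual entropic penalty of seven-ring closure. C9, the only new stereocentre, is set in the reduction: O6–H sits over the carbonyl face from which it forms the hemiketal, and the C7 side chain and C2 lie on that same side, so external hydride should enter from the opposite face and place O9 cis to O6 (9R). The step needs exchange to outrun carbonyl attack by t-BuLi, a single addition and clean 1,2-reduction: the sp2 C–I bond and the comparatively unreactive lactone carbonyl secure the first, the tetrahedral alkoxide 20 held in the bicycle (with no organolithium left) secures the second, and cold reduction of 21 under CeCl3 in the same flask forestalls oxa-Michael addition of O6–H and migration of the exocyclic alkene.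

Step 11
Reactants: 22 diol
Product: 23 C9 monoacetate of 22
Conditions: Ac2O (1.2 equiv), pyridine, DMAP (cat.), CH2Cl2, 0 °C
Reagents that add atoms: acetic anhydride, CC(=O)OC(C)=O
Why: Selective acylation: the allylic C9 hydroxyl, flanked by a CH2 and an sp2 carbon, is far more accessible than the C6 hydroxyl wedged between the methine carbons C5 and C7, so a small excess of anhydride should acetylate C9 only.

Step 12
Reactants: 23 silyl-protected acetate
Product: 24 target, (3aR,4S,5R,7R,8aS)-4-hydroxy-5-[(2S,4E)-6-hydroxy-6-methylhept-4-en-2-yl]-3-methyl-8-methylidene-1,3a,4,5,6,7,8,8a-octahydroazulen-7-yl acetate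
Conditions: HF·pyridine, pyridine, THF, 0 °C
Reagents that add atoms: none
Why: Buffered fluoride-mediated desilylation removes the triethylsilyl group without ionising the tertiary allylic alcohol or touching the acetate.

Compound list
1 | (S)-citronellal, (3S)-3,7-dimethyloct-6-enal | O=CC[C@@H](C)CCC=C(C)C | starting material
2 | SAMP, (2S)-2-(methoxymethyl)pyrrolidin-1-amine | COC[C@@H]1CCCN1N | starting material
3 | (E)-SAMP hydrazone of (S)-citronellal | COC[C@@H]1CCCN1/N=C/C[C@@H](C)CCC=C(C)C | intermediate
4 | methyl bromoacetate | COC(=O)CBr | starting material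
5 | methyl (3R,4S)-3-[(E)-{[(2S)-2-(methoxymethyl)pyrrolidin-1-yl]imino}methyl]-4,8-dimethylnon-7-enoate | COC[C@@H]1CCCN1/N=C/[C@H](CC(=O)OC)[C@@H](C)CCC=C(C)C | intermediate
6 | methyl (3R,4S)-3-formyl-4,8-dimethylnon-7-enoate | O=C[C@H](CC(=O)OC)[C@@H](C)CCC=C(C)C | intermediate
7 | (1-bromovinyl)trimethylsilane | C=C(Br)[Si](C)(C)C | starting material
8 | cyclopent-2-en-1-one | O=C1C=CCC1 | starting material
9 | [1-(trimethylsilyl)vinyl]magnesium bromide | C=C([Mg]Br)[Si](C)(C)C | intermediate
10 | bromomagnesium C4–C5 enolate of (3S)-3-[1-(trimethylsilyl)vinyl]cyclopentanone | C=C([Si](C)(C)C)[C@H]1CCC(O[Mg]Br)=C1 | intermediate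
11 | methyl (3R,4S)-3-[(S)-hydroxy{(1S,5S)-2-oxo-5-[1-(trimethylsilyl)vinyl]cyclopentyl}methyl]-4,8-dimethylnon-7-enoate | C=C([Si](C)(C)C)[C@H]1CCC(=O)[C@@H]1[C@@H](O)[C@H](CC(=O)OC)[C@@H](C)CCC=C(C)C | intermediate
12 | (4R,5S)-4-[(2S)-6-methylhept-5-en-2-yl]-5-{(1S,5S)-2-oxo-5-[1-(trimethylsilyl)vinyl]cyclopentyl}oxolan-2-one | C=C([Si](C)(C)C)[C@H]1CCC(=O)[C@@H]1[C@H]2OC(=O)C[C@@H]2[C@@H](C)CCC=C(C)C | intermediate
13 | β-hydroxy selenide of 12 (C14–SePh, C15–OH; C14 epimers) | C=C([Si](C)(C)C)[C@H]1CCC(=O)[C@@H]1[C@H]2OC(=O)C[C@@H]2[C@@H](C)CCC([Se]c3ccccc3)C(C)(C)O | intermediate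
14 | (4R,5S)-4-[(2S,4E)-6-hydroxy-6-methylhept-4-en-2-yl]-5-{(1S,5S)-2-oxo-5-[1-(trimethylsilyl)vinyl]cyclopentyl}oxolan-2-one | C=C([Si](C)(C)C)[C@H]1CCC(=O)[C@@H]1[C@H]2OC(=O)C[C@@H]2[C@@H](C)C/C=C/C(C)(C)O | intermediate
15 | triethylsilyl ether of 14 | C=C([Si](C)(C)C)[C@H]1CCC(=O)[C@@H]1[C@H]2OC(=O)C[C@@H]2[C@@H](C)C/C=C/C(C)(C)O[Si](CC)(CC)CC | intermediate
16 | (4R,5S)-5-[(1S,5S)-5-(1-iodovinyl)-2-oxocyclopentyl]-4-[(2S,4E)-6-methyl-6-(triethylsilyloxy)hept-4-en-2-yl]oxolan-2-one | C=C(I)[C@H]1CCC(=O)[C@@H]1[C@H]2OC(=O)C[C@@H]2[C@@H](C)C/C=C/C(C)(C)O[Si](CC)(CC)CC | intermediate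
17 | (4R,5S)-5-[(1S,2S,5S)-2-hydroxy-5-(1-iodovinyl)-2-methylcyclopentyl]-4-[(2S,4E)-6-methyl-6-(triethylsilyloxy)hept-4-en-2-yl]oxolan-2-one | C=C(I)[C@H]1CC[C@](C)(O)[C@@H]1[C@H]2OC(=O)C[C@@H]2[C@@H](C)C/C=C/C(C)(C)O[Si](CC)(CC)CC | intermediate
18 | (4R,5S)-5-[(1R,5S)-5-(1-iodovinyl)-2-methylcyclopent-2-en-1-yl]-4-[(2S,4E)-6-methyl-6-(triethylsilyloxy)hept-4-en-2-yl]oxolan-2-one | C=C(I)[C@H]1CC=C(C)[C@@H]1[C@H]2OC(=O)C[C@@H]2[C@@H](C)C/C=C/C(C)(C)O[Si](CC)(CC)CC | intermediate
19 | vinyllithium from 18 | C=C([Li])[C@H]1CC=C(C)[C@@H]1[C@H]2OC(=O)C[C@@H]2[C@@H](C)C/C=C/C(C)(C)O[Si](CC)(CC)CC | intermediate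
20 | bridged lithium hemiketal (O6–C9 bridge, 8-oxabicyclo[3.2.1]octane core fused to the cyclopentene) | C=C1[C@H]2CC=C(C)[C@@H]2[C@H]3O[C@]1(O[Li])C[C@@H]3[C@@H](C)C/C=C/C(C)(C)O[Si](CC)(CC)CC | intermediate
21 | hydroxy enone (C6–OH, C9 ketone, C10 methylidene) | C=C1[C@H]2CC=C(C)[C@@H]2[C@@H](O)[C@@H]([C@@H](C)C/C=C/C(C)(C)O[Si](CC)(CC)CC)CC1=O | intermediate
22 | (3aR,4S,5R,7R,8aS)-3-methyl-8-methylidene-5-[(2S,4E)-6-methyl-6-(triethylsilyloxy)hept-4-en-2-yl]-1,3a,4,5,6,7,8,8a-octahydroazulene-4,7-diol | C=C1[C@H]2CC=C(C)[C@@H]2[C@@H](O)[C@@H]([C@@H](C)C/C=C/C(C)(C)O[Si](CC)(CC)CC)C[C@H]1O | intermediate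
23 | C9 (azulene C7) monoacetate of 22 | C=C1[C@H]2CC=C(C)[C@@H]2[C@@H](O)[C@@H]([C@@H](C)C/C=C/C(C)(C)O[Si](CC)(CC)CC)C[C@H]1OC(C)=O | intermediate
24 | CNP0312076.1 | C=C1[C@H]2CC=C(C)[C@@H]2[C@@H](O)[C@@H]([C@@H](C)C/C=C/C(C)(C)O)C[C@H]1OC(C)=O | target

Total steps: 12. Longest linear sequence: 12 steps (1 → 24).

Steps most likely to fail

Step 4. The hindered α-silylvinyl Grignard reagent may be delivered with poor enantioface discrimination or partly by 1,2-addition, and the aldol selectivity may erode through retro-aldol equilibration. The fallback sets out from 9, 8 and 6 and comes back at 12. Reagent 9 is added to 8 under CuI/LiCl catalysis in the presence of Me3SiCl to give the racemic silyl enol ether F1. MeLi and then ZnCl2 turn it into the regiodefined zinc enolate, which is offered a deficit of enantiopure 6. The enolate enantiomer for which anti-aldol topology and Felkin–Anh attack coincide should react preferentially to 11, and acid-catalysed lactonisation gives 12. Products from the other enolate enantiomer are diastereomers and are removed by chromatography. Control thus passes from the catalyst to the aldehyde.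

Step 10. Direct attack of t-BuLi on the lactone, enolisation of the lactone by the vinyllithium, or decay of the enone (oxa-Michael addition, alkene migration) before reduction may erode the closure. The fallback sets out from 18 and comes back at 22. i-Bu2AlH at −78 °C reduces the lactone to the lactol F2, and CrCl2 with catalytic NiCl2 in DMSO (Nozaki–Hiyama–Kishi reaction) couples the vinyl iodide with the hydroxy-aldehyde tautomer. This gives the allylic alcohol and the free C6 hydroxyl without strong base and without passing through an enone.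

Step 9. Loss of regiocontrol in the dehydration (exocyclic alkene, or the tetrasubstituted C4=C5 alkene if the methyl addition in step 8 was not face-selective) may occur. The fallback sets out from 15 and comes back at 18. Kinetic deprotonation at C3 with KN(SiMe3)2 and trapping with N-(5-chloropyridin-2-yl)bis(trifluoromethanesulfonimide) gives the enol triflate F3. Negishi coupling with ZnMe2 and Pd(PPh3)4 gives the methylcyclopentene vinylsilane F4 with the alkene position fixed by the triflate, and iododesilylation with N-iodosuccinimide then gives 18.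

Further compounds
F1 | step 4 | racemic trimethyl({3-[1-(trimethylsilyl)vinyl]cyclopent-1-en-1-yl}oxy)silane | C=C([Si](C)(C)C)C1CCC(O[Si](C)(C)C)=C1
F2 | step 10 | lactol of 18 (anomers) | C=C(I)[C@H]1CC=C(C)[C@@H]1[C@H]2OC(O)C[C@@H]2[C@@H](C)C/C=C/C(C)(C)O[Si](CC)(CC)CC
F3 | step 9 | C3=C4 enol triflate of 15 | C=C([Si](C)(C)C)[C@H]1CC=C(OS(=O)(=O)C(F)(F)F)[C@@H]1[C@H]2OC(=O)C[C@@H]2[C@@H](C)C/C=C/C(C)(C)O[Si](CC)(CC)CC
F4 | step 9 | methylcyclopentene vinylsilane (18 with SiMe3 in place of I) | C=C([Si](C)(C)C)[C@H]1CC=C(C)[C@@H]1[C@H]2OC(=O)C[C@@H]2[C@@H](C)C/C=C/C(C)(C)O[Si](CC)(CC)CC
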